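**Retrosynthetic overview**

- The strategy rests on the central benzene ring: it carries aryl carbons at C3 and C6 and ester oxygens at C1, C2, C4 and C5. Its three rings and two biaryl bonds are those of commercial 4,4''-dihydroxy-p-terphenyl, so only four C–O bonds are missing.
- The esters are disconnected last: the two (R)-3-hydroxybutanoates at C4/C5 (carried as benzyl ethers), then the C1 acetate and C2 3-phenylpropanoate, from a catechol whose C4/C5 oxygens are held in a di-tert-butylsilylene.
- That 1,2/4,5 differentiation comes from a 2,5-dihydroxy-1,4-benzoquinone, the enol tautomer of a cyclohexane-1,2,4,5-tetrone, which is reached by oxidation of a cyclohexane-1,2,4,5-tetrol.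
- The tetrol comes from double syn-dihydroxylation of the C1=C2 and C4=C5 alkenes of a cis-3,6-diarylcyclohexa-1,4-diene, made by Birch reduction of the terphenyldiol at C3/C6 and benzylation.
- No carbocycle is built: the bought central ring is dearomatised (step 1), oxygenated (step 3) and rearomatised (steps 4 and 5); the only ring closed is the temporary five-membered dioxasilole (step 5).

Key step: step 3

Assumption: the Birch product is drawn and carried as the cis diene; any trans isomer formed alongside would be processed in the same way, because all six stereocentres of the central ring disappear in step 4.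

**Route**

Step 1
Reactants: 1 4,4''-dihydroxy-p-terphenyl
Product: 2 cis-3,6-bis(4-hydroxyphenyl)cyclohexa-1,4-diene
Conditions: Li (5 equiv), NH3/THF, −78 °C; inverse quench into NH4Cl; argon
Reagents that add atoms: none
Why: Birch reduction, in which the phenols are first converted into lithium phenoxides whose rings resist electron uptake, so that the two electrons should enter the central ring and protonation at its two aryl-bearing carbons C3 and C6 (the regiochemistry known for biphenyls, p-terphenyl and hydroxybiaryls) should give the unconjugated 1,4-diene, the relative configuration of C3 and C6 being of no consequence.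

Step 2
Reactants: 2 cis-3,6-bis(4-hydroxyphenyl)cyclohexa-1,4-diene; 3 benzyl bromide
Product: 4 cis-3,6-bis(4-benzyloxyphenyl)cyclohexa-1,4-diene
Conditions: BnBr (2.2 equiv), K2CO3, DMF, 0 °C → rt, argon, degassed solvent
Reagents that add atoms: benzyl bromide (3), BrCc1ccccc1
Why: Williamson ether synthesis in which carbonate deprotonates only the phenols and not the doubly allylic C3–H and C6–H bonds, so the 1,4-diene should be neither isomerised nor aromatised and its two stereocentres are untouched.

Step 3
Reactants: 4 cis-3,6-bis(4-benzyloxyphenyl)cyclohexa-1,4-diene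
Product: 6 all-cis-3,6-bis(4-benzyloxyphenyl)cyclohexane-1,2,4,5-tetrol (meso; both aryl groups anti to the four hydroxyls), via cyclohexenediol 5 (not isolated)
Conditions: OsO4 (5 mol %), N-methylmorpholine N-oxide (3 equiv), acetone/THF/H2O, rt, argon
Reagents that add atoms: osmium tetroxide (oxygen carrier), O=[Os](=O)(=O)=O; N-methylmorpholine N-oxide, C[N+]1([O-])CCOCC1; water, O
Why: OsO4 adds across each ring alkene by a concerted [3+2] cycloaddition to give a hexavalent osmium glycolate, which water hydrolyses while the N-oxide returns the metal to octavalent OsO4, so that the four C–O bonds at C1, C2, C4 and C5 are made with catalytic osmium. The closest known reaction type is the OsO4-catalysed double dihydroxylation of cyclohexa-1,4-dienes to cyclohexane-1,2,4,5-tetrols with an amine N-oxide as terminal oxidant. No ring is closed in this step. Each of the four new stereocentres is set by the suprafacial cycloaddition (cis within each diol) and by the two cis aryl groups at C3 and C6, which shield one face so that both diols should form on the opposite face and give the all-cis meso tetrol. The selectivity the step needs is chemoselectivity for alkene oxidation over dehydrogenation of the doubly allylic, benzylic C3–H and C6–H bonds back to the terphenyl, and it is secured by an oxidant pair that does not abstract hydrogen, a base-free medium and exclusion of air. Facial selectivity is not needed, because every stereocentre of the central ring is erased in step 4.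

Step 4
Reactants: 6 all-cis-3,6-bis(4-benzyloxyphenyl)cyclohexane-1,2,4,5-tetrol
Product: 8 2,5-dihydroxy-3,6-bis(4-benzyloxyphenyl)-1,4-benzoquinone, via tetraketone 7 (not isolated)
Conditions: IBX (2-iodoxybenzoic acid, 6 equiv), DMSO, rt
Reagents that add atoms: none
Why: IBX oxidation of secondary alcohols, which converts 1,2-diols into 1,2-diketones without glycol cleavage under neutral conditions, should give the 1,2,4,5-tetraketone, which is the keto tautomer of the dihydroxyquinone and enolises at the doubly activated Ar–CH positions C3 and C6, erasing all six ring stereocentres.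

Step 5
Reactants: 8 2,5-dihydroxy-3,6-bis(4-benzyloxyphenyl)-1,4-benzoquinone
Product: 10 4,7-bis(4-benzyloxyphenyl)-2,2-di-tert-butyl-1,3,2-benzodioxasilole-5,6-diol, via silylene ortho-quinone 9 (not isolated)
Conditions: tBu2Si(OTf)2 (1.05 equiv, slow addition), 2,6-lutidine, CH2Cl2, −20 °C → rt; then aq. Na2S2O4, rt, argon
Reagents that add atoms: di-tert-butylsilyl bis(trifluoromethanesulfonate), CC(C)(C)[Si](OS(=O)(=O)C(F)(F)F)(OS(=O)(=O)C(F)(F)F)C(C)(C)C
Why: Proposed new method: O-silylation of one enolic hydroxyl places a silyl triflate beside the neighbouring quinone carbonyl, whose oxygen should close the five-membered dioxasilole while the remote hydroxyl gives up its proton, so that the quinone is trapped as its 4,5-dioxy-1,2-benzoquinone tautomer (the silicon counterpart of the known condensation of 2,5-dihydroxy-1,4-benzoquinones with 1,2-diamines through that tautomer, and of the standard di-tert-butylsilylene protection of catechols), only one bridge being possible because the quinone holds just two hydroxyls, after which Na2S2O4 reduces the ortho-quinone to the catechol.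

Step 6
Reactants: 10 4,7-bis(4-benzyloxyphenyl)-2,2-di-tert-butyl-1,3,2-benzodioxasilole-5,6-diol; 11 3-phenylpropanoyl chloride
Product: 12 6-hydroxy-4,7-bis(4-benzyloxyphenyl)-2,2-di-tert-butyl-1,3,2-benzodioxasilol-5-yl 3-phenylpropanoate
Conditions: 11 (1.0 equiv, added over 1 h), pyridine (3 equiv), CH2Cl2, −40 °C, argon
Reagents that add atoms: 3-phenylpropanoyl chloride (11), O=C(Cl)CCc1ccccc1
Why: O-acylation of a phenol with an acid chloride and pyridine, in which the two hydroxyls are equivalent by symmetry so only one monoester can form, and the limiting acid chloride together with the lower reactivity of the remaining hindered, hydrogen-bonded hydroxyl should hold the reaction largely at the monoester (diester is separated and unreacted diol recycled).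

Step 7
Reactants: 12 6-hydroxy-4,7-bis(4-benzyloxyphenyl)-2,2-di-tert-butyl-1,3,2-benzodioxasilol-5-yl 3-phenylpropanoate
Product: 13 6-acetoxy-4,7-bis(4-benzyloxyphenyl)-2,2-di-tert-butyl-1,3,2-benzodioxasilol-5-yl 3-phenylpropanoate
Conditions: Ac2O, pyridine, CH2Cl2, 0 °C → rt
Reagents that add atoms: acetic anhydride, CC(=O)OC(C)=O
Why: acetylation of a phenol with acetic anhydride and pyridine, the small acetyl group being placed last on the hydroxyl that lies between an aryl group and an acyloxy group, and any prior migration of the phenylpropanoyl group between the two adjacent oxygens being degenerate.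

Step 8
Reactants: 13 6-acetoxy-4,7-bis(4-benzyloxyphenyl)-2,2-di-tert-butyl-1,3,2-benzodioxasilol-5-yl 3-phenylpropanoate
Product: 14 2-acetoxy-4,5-dihydroxy-3,6-bis(4-benzyloxyphenyl)phenyl 3-phenylpropanoate
Conditions: HF·pyridine, THF/pyridine, 0 °C
Reagents that add atoms: none
Why: fluoride-mediated desilylation of the aryl silylene under buffered conditions that aryl esters and benzyl ethers tolerate, with acyl transfer to the freed C4/C5 hydroxyls excluded because they are separated from the C1/C2 esters by the aryl-bearing carbons.

Step 9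
Reactants: 15 methyl (R)-3-hydroxybutanoate
Product: 16 methyl (R)-3-(benzyloxy)butanoate
Conditions: benzyl 2,2,2-trichloroacetimidate, TfOH (cat.), CH2Cl2/cyclohexane, 0 °C → rt
Reagents that add atoms: benzyl 2,2,2-trichloroacetimidate, N=C(OCc1ccccc1)C(Cl)(Cl)Cl
Why: acid-catalysed O-benzylation with a trichloroacetimidate, which avoids the basic conditions that would cause elimination or retro-aldol cleavage of the β-hydroxy ester and leaves the C–O bond of the (R) stereocentre intact.

Step 10
Reactants: 16 methyl (R)-3-(benzyloxy)butanoate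
Product: 17 (R)-3-(benzyloxy)butanoic acid
Conditions: LiOH, THF/H2O, 0 °C → rt; then aq. HCl
Reagents that add atoms: lithium hydroxide, [Li+].[OH-]
Why: ester saponification, in which the stereocentre is β to the carbonyl and therefore not epimerisable, and the low temperature disfavours β-elimination of benzyl alcohol.

Step 11
Reactants: 14 2-acetoxy-4,5-dihydroxy-3,6-bis(4-benzyloxyphenyl)phenyl 3-phenylpropanoate; 17 (R)-3-(benzyloxy)butanoic acid
Product: 18 2-acetoxy-3,6-bis(4-benzyloxyphenyl)-4,5-bis[(R)-3-(benzyloxy)butanoyloxy]phenyl 3-phenylpropanoate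
Conditions: 17 (2.4 equiv), N,N'-diisopropylcarbodiimide (2.6 equiv), DMAP (0.2 equiv), CH2Cl2, 0 °C → rt
Reagents that add atoms: (R)-3-(benzyloxy)butanoic acid (17), OC(=O)C[C@@H](C)OCc1ccccc1
Why: Steglich esterification of both phenols under near-neutral conditions with only catalytic DMAP, so the aryl esters already present should not scramble and the two (R) centres, remote from the reacting carboxyl, are carried through unchanged.

Step 12
Reactants: 18 2-acetoxy-3,6-bis(4-benzyloxyphenyl)-4,5-bis[(R)-3-(benzyloxy)butanoyloxy]phenyl 3-phenylpropanoate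
Product: 19 Curtisian V
Conditions: H2 (1 atm), 10% Pd/C, EtOAc, rt
Reagents that add atoms: none
Why: catalytic hydrogenolysis of the two aryl benzyl ethers and the two alkyl benzyl ethers in a neutral, non-nucleophilic solvent, which the four aryl esters tolerate, and which cleaves only O–CH2Ph bonds so the (R) centres keep their configuration.

**Compound list**

1 | 4,4''-dihydroxy-p-terphenyl | Oc1ccc(-c2ccc(-c3ccc(O)cc3)cc2)cc1 | starting material
2 | cis-3,6-bis(4-hydroxyphenyl)cyclohexa-1,4-diene | Oc1ccc([C@@H]2C=C[C@H](c3ccc(O)cc3)C=C2)cc1 | intermediate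
3 | benzyl bromide | BrCc1ccccc1 | starting material
4 | cis-3,6-bis(4-benzyloxyphenyl)cyclohexa-1,4-diene | c1cc(OCc2ccccc2)ccc1[C@@H]1C=C[C@H](c2ccc(OCc3ccccc3)cc2)C=C1 | intermediate
5 | 3,6-bis(4-benzyloxyphenyl)cyclohex-4-ene-1,2-diol, cis-diol on the face opposite the two cis aryl groups (meso; formed in the flask, not isolated) | O[C@H]1[C@@H](O)[C@H](c2ccc(OCc3ccccc3)cc2)C=C[C@@H]1c1ccc(OCc2ccccc2)cc1 | intermediate
6 | all-cis-3,6-bis(4-benzyloxyphenyl)cyclohexane-1,2,4,5-tetrol, four hydroxyls on one face and both aryl groups on the other (meso) | O[C@H]1[C@@H](O)[C@H](c2ccc(OCc3ccccc3)cc2)[C@@H](O)[C@@H](O)[C@@H]1c1ccc(OCc2ccccc2)cc1 | intermediate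
7 | 3,6-bis(4-benzyloxyphenyl)cyclohexane-1,2,4,5-tetrone (cis as formed, configurationally labile; not isolated) | O=C1C(=O)[C@H](c2ccc(OCc3ccccc3)cc2)C(=O)C(=O)[C@@H]1c1ccc(OCc2ccccc2)cc1 | intermediate
8 | 2,5-dihydroxy-3,6-bis(4-benzyloxyphenyl)-1,4-benzoquinone | O=C1C(O)=C(c2ccc(OCc3ccccc3)cc2)C(=O)C(O)=C1c1ccc(OCc2ccccc2)cc1 | intermediate
9 | 4,7-bis(4-benzyloxyphenyl)-2,2-di-tert-butyl-1,3,2-benzodioxasilole-5,6-dione (not isolated) | O=C1C(=O)C(c2ccc(OCc3ccccc3)cc2)=C2O[Si](C(C)(C)C)(C(C)(C)C)OC2=C1c1ccc(OCc2ccccc2)cc1 | intermediate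
10 | 4,7-bis(4-benzyloxyphenyl)-2,2-di-tert-butyl-1,3,2-benzodioxasilole-5,6-diol | Oc1c(O)c(-c2ccc(OCc3ccccc3)cc2)c2O[Si](C(C)(C)C)(C(C)(C)C)Oc2c1-c1ccc(OCc2ccccc2)cc1 | intermediate
11 | 3-phenylpropanoyl chloride | O=C(Cl)CCc1ccccc1 | starting material
12 | 6-hydroxy-4,7-bis(4-benzyloxyphenyl)-2,2-di-tert-butyl-1,3,2-benzodioxasilol-5-yl 3-phenylpropanoate | O=C(CCc1ccccc1)Oc1c(O)c(-c2ccc(OCc3ccccc3)cc2)c2O[Si](C(C)(C)C)(C(C)(C)C)Oc2c1-c1ccc(OCc2ccccc2)cc1 | intermediate
13 | 6-acetoxy-4,7-bis(4-benzyloxyphenyl)-2,2-di-tert-butyl-1,3,2-benzodioxasilol-5-yl 3-phenylpropanoate | CC(=O)Oc1c(OC(=O)CCc2ccccc2)c(-c2ccc(OCc3ccccc3)cc2)c2O[Si](C(C)(C)C)(C(C)(C)C)Oc2c1-c1ccc(OCc2ccccc2)cc1 | intermediate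
14 | 2-acetoxy-4,5-dihydroxy-3,6-bis(4-benzyloxyphenyl)phenyl 3-phenylpropanoate | CC(=O)Oc1c(OC(=O)CCc2ccccc2)c(-c2ccc(OCc3ccccc3)cc2)c(O)c(O)c1-c1ccc(OCc2ccccc2)cc1 | intermediate
15 | methyl (R)-3-hydroxybutanoate | COC(=O)C[C@@H](C)O | starting material
16 | methyl (R)-3-(benzyloxy)butanoate | COC(=O)C[C@@H](C)OCc1ccccc1 | intermediate
17 | (R)-3-(benzyloxy)butanoic acid | OC(=O)C[C@@H](C)OCc1ccccc1 | intermediate
18 | 2-acetoxy-3,6-bis(4-benzyloxyphenyl)-4,5-bis[(R)-3-(benzyloxy)butanoyloxy]phenyl 3-phenylpropanoate | CC(=O)Oc1c(OC(=O)CCc2ccccc2)c(-c2ccc(OCc3ccccc3)cc2)c(OC(=O)C[C@@H](C)OCc2ccccc2)c(OC(=O)C[C@@H](C)OCc2ccccc2)c1-c1ccc(OCc2ccccc2)cc1 | intermediate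
19 | Curtisian V, 2-acetoxy-4,5-bis[(R)-3-hydroxybutanoyloxy]-3,6-bis(4-hydroxyphenyl)phenyl 3-phenylpropanoate | CC(=O)Oc1c(OC(=O)CCc2ccccc2)c(-c2ccc(O)cc2)c(OC(=O)C[C@@H](C)O)c(OC(=O)C[C@@H](C)O)c1-c1ccc(O)cc1 | target

**Step count**

Total: 12 steps. Longest linear sequence: 10 steps (steps 1 to 8, then 11 and 12); the side-chain acid 17 is made in 2 steps (9 and 10).

**Three steps most likely to fail**

Step 5 (silylene bridging of the quinone). Closure of the mono-silylated quinone onto the neighbouring carbonyl oxygen may be slower than intermolecular silylation, or the vinylogous silyl ester may hydrolyse before it is reduced. The fallback uses known chemistry, sets out from 8 and returns at 10. Quinone 8 is first reduced with aqueous Na2S2O4 under argon to 3,6-bis(4-benzyloxyphenyl)benzene-1,2,4,5-tetrol F1. This air-sensitive tetrol is treated at low temperature with one equivalent of tBu2Si(OTf)2 and 2,6-lutidine, the ordinary silylene protection of a catechol. The mono-silylene 10 is separated from doubly protected and unprotected material, the latter being recycled.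

Step 4 (fourfold oxidation). The hypervalent iodine oxidant may cleave the C–C bond of the cis-glycols instead of oxidising them, or the oxidation may stall at partly oxidised stages. The fallback sets out from 6 and returns at 8, and never exposes a free glycol to an oxidant that can cleave it. Tetrol 6 is heated with Bu2SnO in toluene with azeotropic removal of water to give the bis(dibutylstannylene) acetal F2. Brominolysis with Br2 in CH2Cl2 at 0 °C, which oxidises one carbinol of each stannylene without breaking the C–C bond, should give 2,5-dihydroxy-3,6-bis(4-benzyloxyphenyl)cyclohexane-1,4-dione F3 (drawn as one regioisomer; the other converges). The two acyloins of F3 are then oxidised with Cu(OAc)2 in aqueous acetic acid, the classical acyloin-to-diketone oxidation, and tautomerisation delivers 8.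

Step 1 (Birch reduction of the free diol). The doubly deprotonated substrate may dissolve poorly and take up electrons sluggishly, an outer ring may be over-reduced, or the diene may re-aromatise during work-up. The fallback sets out from 1 and returns at 2, and reduces a neutral ether instead of a polyanion. Diol 1 is protected with chloromethyl methyl ether and iPr2NEt as 4,4''-bis(methoxymethoxy)-p-terphenyl F4. Birch reduction with Li (2.2 equiv) in NH3/THF without added alcohol, quenched with NH4Cl, should reduce the central ring, as is known for alkoxybiaryls, to cis-3,6-bis[4-(methoxymethoxy)phenyl]cyclohexa-1,4-diene F5. Brief treatment with catalytic HCl in MeOH/THF under argon removes the acetals and gives 2.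

**Further compounds**

F1 | step 5 | 3,6-bis(4-benzyloxyphenyl)benzene-1,2,4,5-tetrol | Oc1c(O)c(-c2ccc(OCc3ccccc3)cc2)c(O)c(O)c1-c1ccc(OCc2ccccc2)cc1
F2 | step 4 | bis(dibutylstannylene) acetal of tetrol 6 (drawn as the monomer) | O1[C@H]2[C@@H](O[Sn]1(CCCC)CCCC)[C@H](c1ccc(OCc3ccccc3)cc1)[C@H]3O[Sn](CCCC)(CCCC)O[C@H]3[C@@H]2c1ccc(OCc2ccccc2)cc1
F3 | step 4 | 2,5-dihydroxy-3,6-bis(4-benzyloxyphenyl)cyclohexane-1,4-dione (all substituent configurations as in 6) | O=C1[C@@H](O)[C@H](c2ccc(OCc3ccccc3)cc2)C(=O)[C@@H](O)[C@@H]1c1ccc(OCc2ccccc2)cc1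
F4 | step 1 | 4,4''-bis(methoxymethoxy)-p-terphenyl | COCOc1ccc(-c2ccc(-c3ccc(OCOC)cc3)cc2)cc1
F5 | step 1 | cis-3,6-bis[4-(methoxymethoxy)phenyl]cyclohexa-1,4-diene | COCOc1ccc([C@@H]2C=C[C@H](c3ccc(OCOC)cc3)C=C2)cc1
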